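The ratio of substrate left to substrate charged is what I follow, written as the log-left L = ln(charged/left), which rises in step with time in a pseudo-first-order reaction.

| flask | substrate | partner | free catalyst | remark | time |
|---|---|---|---|---|---|
| dawn | 0.040 M | 0.15 M | 1 mM | run made earlier |  |
| winter | 0.062 M | 0.15 M | 1 mM | run made earlier |  |
| spring | 0.050 M | 0.19 M | 1 mM | run made earlier |  |
| Wednesday's | 0.080 M | 0.250 M | 1.0 mM |  | 50 min |
| Sunday's | 0.050 M | 0.150 M | 1.0 mM |  | 50 min |

- dawn (time / min: product / %, substrate / %): 8.00: 10.9, 88.8; 15.0: 17.4, 83.3; 20.0: 21.4, 78.5; 30.0: 27.1, 72.3; 40.0: 32.4, 66.8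
- winter (time / min: product / %, substrate / %): 8.00: 8.8, 90.7; 15.0: 14.4, 85.5; 20.0: 17.3, 82.3; 30.0: 22.8, 77.4; 40.0: 27.2, 73.0
- spring (time / min: product / %, substrate / %): 3.00: 4.5, 95.7; 5.00: 7.3, 93.1; 10.0: 13.1, 87.7; 20.0: 20.9, 78.8; 40.0: 31.9, 67.5

(standard deviation of a reading: 0.3 percentage points)

1. which of the two ends with the higher amount of product, in percent of the substrate charged ("neither" if they lie within 2 percentage points) (Wednesday's / Sunday's / neither)
2. product at the end, in percent of the substrate charged, Wednesday's
3. product at the end, in percent of the substrate charged, Sunday's

At 40.0 min the dawn run has L = 0.403, and the winter run, with the same partner and more substrate, has 0.315. So I let L fall as a power of the substrate charge, and I call that power, the slope of ln L against the logarithm of the charge taken positive, the substrate power: 0.567. In the spring run L goes from 0.238 at 20.0 min to 0.393 at 40.0 min, so it grows as time to the power 0.722, which is below one.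

Sunday's substrate charge lowers dawn's L to 0.356 at 40.0 min, and the stretch to 50 min raises it to 0.418, so Sunday's ends near 34.1% product. The spring run has Sunday's substrate with more partner, and its L against that 0.356 gives a partner power of 0.424, which puts Wednesday's at 32.8%.

That power is the weak link, since the spring run moves the partner by a factor of 1.27 and Wednesday's needs 1.67. So I read it again at 20.0 min, where it comes to 0.468. The mean, 0.446, gives Wednesday's 33.1%, which lies 1 percentage point below Sunday's, inside the margin, so I commit to neither.

The forecast, close to my figures but not equal to them, gives 32.3% for Wednesday's, 33.9% for Sunday's and neither, holding that “Spring implies only about half order in partner”.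

The flask gives 33.6% for Wednesday's and 33.7% for Sunday's, so the answer is neither.

    partner + free catalyst → catalyst intermediate A (k = 0.380 L mol⁻¹ s⁻¹)
    substrate + catalyst intermediate A ⇌ catalyst intermediate B (K = 2.90 L mol⁻¹, k = 0.770 L mol⁻¹ s⁻¹)
    catalyst intermediate B ⇌ free catalyst + product (K = 0.0170 M, k = 0.310 s⁻¹)

At the end of Wednesday's, catalyst intermediate A, the resting state, holds 83.2% of the catalyst, catalyst intermediate B 10.9% and free catalyst 5.90%. Wednesday's log-left is now 0.411, and the substrate power 0.567 carries it to a further flask, like Wednesday's but with 0.20 M of substrate, as L = 0.245. That means 78.3% of its substrate left, and that flask ends with unbound substrate at 79% of its charge.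

The runs were computed on assumed constants, and the scatter is random.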